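## The problem

The target 24 is a 1,4-naphthoquinone. Ring B (C1–C4, C4a, C8a) carries the carbonyl groups at C1 and C4 and one alkene, C2=C3; the benzenoid ring A carries a methoxy group at C5 and a free hydroxyl at C8. C2 bears a six-carbon chain whose first carbon, C1′, is the only stereocentre (S); it is esterified with 3-methylbut-2-enoic acid and followed by a CH2 group and a trisubstituted C3′=C4′ alkene. Nothing in the bicycle is symmetric: the two ring A oxygens differ, and the chain must sit next to C1, the carbonyl peri to C8–OH, and not on C3. A plan that makes the quinone by oxidising a naphthalene must in addition choose ring B over the equally electron-rich ring A. C1′ has no neighbouring stereocentre to lean on, so it must be set by a reagent or brought in. Once set it is fragile, because it is allylic to C2=C3 and its acyloxy group becomes a leaving group as soon as the quinone is reduced or enolised. The quinone (base, nucleophiles), the prenyl-type alkene (acid, electrophilic halogen), the enoate and the peri-phenol likewise forbid harsh conditions late in the route. The feature that opens the molecule is that ring B holds exactly one C=C, lying between C1 and C4, both bonded directly to ring A. With C1 and C4 lowered to carbinols, cutting C2=C3 leaves a benzene with two neighbouring allylic carbinol arms: a 1-hydroxyallyl arm next to C5–OMe and a 1-hydroxy-2-methylidenealkyl arm next to C8–O. Ring-closing metathesis rejoins them, and both carbinols are oxidised afterwards, so their configuration does not matter.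

## Retrosynthesis

The last bond made is the ester C–O at C1′: 24 is cut into hydroxy quinone 22 and acid 23. Carrying the ester from the start would save one step. It would, however, sit β to an alkenyl–metal bond in the fragment coupling, next to a free carbinol afterwards, and finally on a quinone under fluoride; each invites loss or migration of the acyl group. 22 lacks only five carbons. The forward reaction must acylate the aliphatic hydroxyl and leave the hydrogen-bonded C8 phenol alone.

22 is traced to the bis-silyl quinone 21 (two O–Si bonds), and 21 to diol 20 by lowering C1 and C4 from carbonyl to carbinol. The phenol stays silylated through the oxidation because a free para-methoxyphenol ring would itself be oxidised; C1′ stays silylated so that only the two ring carbinols react. The gain is that the quinone arises by alcohol oxidation alone, with no arene to oxidise and so no choice between rings A and B. The oxidant must be neutral and fast, since the diol loses water easily.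

In 20 the bond to cut is C2=C3, which leads to the diene diol 19. The neighbouring cuts are less attractive. C1–C8a or C4–C4a (acylation or annulation onto ring A) would reopen the question of which ring A position reacts. C2–C1′ would leave an unsymmetrical quinone or naphthalene to be substituted regioselectively. 19 is monocyclic, and the position of each arm relative to OMe and OSi is fixed when the arm is attached. The forward step must pick the vinyl/1,1-disubstituted pair among three alkenes without isomerising or ionising allylic carbinols.

19 comes from 18 by removal of one triethylsilyl group, and 18 is cut at C1–C2 into aldehyde 17 and alkenyl iodide 9. The reverse polarity, an aryl-metal adding to a 2-methylidene aldehyde, would need an unstable enal. The carbinol of the allyl arm is kept as its silyl ether through this coupling because the free hydroxy aldehyde would close to a lactol. The two halves are of similar size, so the route is convergent. The coupling must add an alkenyl group to a doubly ortho-substituted aldehyde and spare three silyl ethers, which a chromium-mediated, nickel-catalysed addition does.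

17 is taken back to bromide 15 (C–CHO bond, by halogen–metal exchange and formylation). 15 is taken back to silyl ether 11 and acrolein 12 (aryl–carbinol bond, by deprotonation of the one C–H flanked by bromine and methoxy). 11 is the silyl ether of commercial phenol 10. The regiochemistry of the whole quinone is decided here, by the purchase of 10: the carbon bearing bromine, next to the silyloxy group, becomes C1, and the carbon between bromine and methoxy becomes C4. An acetal-protected salicylaldehyde would serve the same end but costs one more step and an acidic unmasking beside an allylic silyl ether. The forward steps need a regioselective lithiation and an exchange that outruns silyl migration.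

9 is derived from silyl ether 7 by adding H and I across the terminal alkyne with iodine on the internal carbon. A tin-based hydrometalation is chosen because a protic hydroiodination would also add to the trisubstituted alkene. 7 comes from alcohol 6, 6 from its C-silyl derivative 5, and 5 from ynone 4 by reduction of the ketone, the step that creates C1′. Opening a chiral-pool epoxide with an isobutenyl nucleophile would set the same centre without a catalyst. Turning the remaining CH2O group into the alkyne would then cost an oxidation, a homologation and two protecting-group changes. 4 is cut at the acyl–alkyne bond into Weinreb amide 3 and a silylacetylide, and 3 is the amide of commercial acid 1. The reduction must be reagent-controlled and must not move the skipped C5=C6 alkene into conjugation.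

## Roads not taken

Alternative 1: The cut falls on C2–C1′ and C2′–C3′ at once, on a naphthalene whose ring B is still aromatic. Forward, the naphthyl boronate A2 takes up vinyllithium A3 to give a vinyl boronate complex. A chiral palladium catalyst carrying the alkenyl group of triflate A4 then triggers a 1,2-shift of the naphthyl group from boron to carbon, so that both bonds form together and the ligand sets C1′ in boronate A1.
- Merits: the whole chain and its stereocentre arrive in one catalytic step, and oxidation of C–B with retention gives the carbinol. In stereocentre economy this road is better than the chosen plan, which spends six steps on 9.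
- Weak points: A2 presupposes a 1,5,8-trioxygenated naphthalene with all three oxygens differentiated and boron at C2, so the regiochemical problem is moved upstream, not solved. The migrating aryl group is flanked by an ortho acetal, which slows the shift and usually erodes selectivity. A1 has C4 as C–H, so the quinone must come from oxidation of an arene in which ring A, a hydroquinone diether, competes with ring B, and this in the presence of a benzylic carbinol derivative and the prenyl alkene.
- Comparison: against the better convergence at C1′, the chosen plan sets the fact that C1 and C4 arrive as carbinols, so quinone formation is an alcohol oxidation with no ring choice.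

Alternative 2: The cut removes ring A (C5–C6, C7–C8, C8–C8a). Forward, the zerovalent chromium carbene complex A6, ethynyltrimethylsilane A7 and one carbonyl ligand combine in a Dötz benzannulation to naphthol A5, with the carbene methoxyl on C5 and the carbonyl oxygen as C8–OH.
- Merits: the two ring A oxygens are told apart by the mechanism itself, which answers the central constitutional question at least as well as the chosen plan, where the same distinction is simply bought with 10. The stereocentre rides on a simple benzene.
- Weak points: chromium is stoichiometric, and A6 must be made from an aryllithium bearing the chiral chain. The electrophilic carbene shares a molecule with a trisubstituted alkene at the temperature of the annulation. Ring B arrives as a hydroquinone dimethyl ether, so the final oxidative demethylation must take ring B and spare the more electron-rich phenolic ring A; if it does not, the isomeric quinone forms, so the C8 hydroxyl has to be deactivated first. The C–Si bond must be cleaved and the silyl ether at C1′ exchanged for the ester.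
- Comparison: step counts are similar. The chosen plan has to set against the elegant ring A construction only that it never oxidises an arene.

Alternative 3: The cut is at C4a–C5 and C8a–C8, with ring A drawn from a furan. Forward, a fluoride source releases a 3-alkoxyaryne from silyl triflate A9; it adds 2-methoxyfuran A10, and the bridged ketal opens in the flask to naphthol A8 with C5–OMe and C8–OH.
- Merits: this is the shortest assembly of the bicycle, it needs no metal, and the ester and stereocentre are carried in on a benzene. In brevity of the core construction it is better than the chosen plan.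
- Weak points: the regiochemistry rests on the distortion of the aryne by one alkoxy group and would give constitutional isomers where it fails. Fluoride meets a benzylic ester. A8 has C1 as C–H and ring A as a free para-methoxyphenol, so an oxidation meant for ring B will take ring A first and give the wrong quinone. A9 itself needs several steps.
- Comparison: the chosen plan is longer but delivers each ring B carbon at the right oxidation level and each substituent at a position fixed by connectivity.

Key step: step 12

Remark on the chemistry: the carbinol carbons that become C1 and C4 are formed without control and carried as mixtures of epimers, because both end as carbonyl carbons; names and SMILES leave them undefined.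

## Steps

Step 1
Reactants: 1 4-methylpent-3-enoic acid
Product: 3 N-methoxy-N,4-dimethylpent-3-enamide, via acyl imidazole 2 (not isolated)
Conditions: CDI, CH2Cl2, 0 °C → rt; then MeNH(OMe)·HCl, rt
Reagents that add atoms: N,O-dimethylhydroxylamine hydrochloride, CNOC.Cl
Why: Carbonyldiimidazole activation and aminolysis is the standard mild route to a Weinreb amide; no strong base is present, so the β,γ-alkene should stay out of conjugation.

Step 2
Reactants: 3 N-methoxy-N,4-dimethylpent-3-enamide
Product: 4 6-methyl-1-(trimethylsilyl)hept-5-en-1-yn-3-one
Conditions: Me3SiC≡CH, n-BuLi, THF, −78 °C; then 3, −78 → 0 °C; aq. NH4Cl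
Reagents that add atoms: ethynyltrimethylsilane, C#C[Si](C)(C)C
Why: Weinreb ketone synthesis: the lithium acetylide adds once and the chelated adduct collapses only on quenching, so the base-sensitive skipped enynone is released into a buffered aqueous phase.

Step 3
Reactants: 4 6-methyl-1-(trimethylsilyl)hept-5-en-1-yn-3-one
Product: 5 (S)-6-methyl-1-(trimethylsilyl)hept-5-en-1-yn-3-ol
Conditions: Ru[(S,S)-TsDPEN](p-cymene) (1 mol%), i-PrOH, rt
Reagents that add atoms: none
Why: Noyori asymmetric transfer hydrogenation of an alkynyl ketone: hydride and proton pass from Ru–H/N–H in a six-membered transition state in which the alkynyl group takes the place of the aryl group of an aryl ketone, so the (S,S)-ligand should give the (S)-carbinol; the neutral amido complex avoids base-induced migration of the C5=C6 alkene.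

Step 4
Reactants: 5 (S)-6-methyl-1-(trimethylsilyl)hept-5-en-1-yn-3-ol
Product: 6 (S)-6-methylhept-5-en-1-yn-3-ol
Conditions: K2CO3 (0.2 equiv), MeOH, 0 °C → rt
Reagents that add atoms: none
Why: Methanolysis of the alkynyl C–Si bond with catalytic carbonate is routine and leaves the carbinol centre untouched.

Step 5
Reactants: 6 (S)-6-methylhept-5-en-1-yn-3-ol
Product: 7 (S)-tert-butyldimethyl[(6-methylhept-5-en-1-yn-3-yl)oxy]silane
Conditions: TBSCl, imidazole, DMF, rt
Reagents that add atoms: tert-butyldimethylsilyl chloride, CC(C)(C)[Si](C)(C)Cl
Why: Standard silylation; the silyl ether stands in for the final ester through the organometallic steps, where a carboxylate on C1′ could be expelled from an alkenylmetal or shift to the neighbouring carbinol.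

Step 6
Reactants: 7 (S)-tert-butyldimethyl[(6-methylhept-5-en-1-yn-3-yl)oxy]silane
Product: 9 (S)-tert-butyl[(2-iodo-6-methylhepta-1,5-dien-3-yl)oxy]dimethylsilane, via alkenylstannane 8 (not isolated)
Conditions: Bu3SnH, Mo(CO)3(CNtBu)3 (5 mol%), hydroquinone (cat.), THF, 55 °C; then I2, CH2Cl2, 0 °C
Reagents that add atoms: iodine, II
Why: Molybdenum–isonitrile-catalysed hydrostannation of propargylic oxygenated terminal alkynes places tin on the internal carbon, and iododestannylation is an ipso substitution much faster than any reaction of iodine with the trisubstituted alkene; the stereocentre is not involved.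

Step 7
Reactants: 10 2-bromo-4-methoxyphenol
Product: 11 (2-bromo-4-methoxyphenoxy)triisopropylsilane
Conditions: TIPSCl, imidazole, DMF, rt
Reagents that add atoms: triisopropylsilyl chloride, CC(C)[Si](Cl)(C(C)C)C(C)C
Why: Phenol silylation; the bulky silyl group resists the bases used later and shields its own ortho position from deprotonation.

Step 8
Reactants: 11 (2-bromo-4-methoxyphenoxy)triisopropylsilane; 12 acrolein
Product: 15 {2-bromo-4-methoxy-3-[1-(triethylsilyloxy)prop-2-en-1-yl]phenoxy}triisopropylsilane (racemic), via aryllithium 13 (not isolated), via lithium alkoxide 14 (not isolated)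
Conditions: LiN(iPr)2, THF, −78 °C; acrolein, −78 °C; Et3SiCl, −78 → 0 °C
Reagents that add atoms: chlorotriethylsilane, CC[Si](Cl)(CC)CC
Why: Directed ortho-lithiation: the C–H flanked by bromine and methoxy is the most acidic on the ring, the aryllithium is stable at −78 °C and adds 1,2 to acrolein, and the alkoxide is silylated in the same flask; the new carbinol centre is racemic and is oxidised in step 13.

Step 9
Reactants: 15 {2-bromo-4-methoxy-3-[1-(triethylsilyloxy)prop-2-en-1-yl]phenoxy}triisopropylsilane
Product: 17 3-methoxy-2-[1-(triethylsilyloxy)prop-2-en-1-yl]-6-(triisopropylsilyloxy)benzaldehyde (racemic), via aryllithium 16 (not isolated)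
Conditions: t-BuLi (2.1 equiv), Et2O, −78 °C; DMF, −78 → 0 °C; aq. NH4Cl
Reagents that add atoms: N,N-dimethylformamide, CN(C)C=O
Why: Bromine–lithium exchange followed by formylation with a formamide; exchange at −78 °C in ether is faster than anionic silyl migration, and the silylated carbinol cannot close onto the new aldehyde as a lactol.

Step 10
Reactants: 17 3-methoxy-2-[1-(triethylsilyloxy)prop-2-en-1-yl]-6-(triisopropylsilyloxy)benzaldehyde; 9 (S)-tert-butyl[(2-iodo-6-methylhepta-1,5-dien-3-yl)oxy]dimethylsilane
Product: 18 (3S)-3-(tert-butyldimethylsilyloxy)-1-{3-methoxy-2-[1-(triethylsilyloxy)prop-2-en-1-yl]-6-(triisopropylsilyloxy)phenyl}-6-methyl-2-methylidenehept-5-en-1-ol (mixture of carbinol epimers)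
Conditions: CrCl2 (5 equiv), NiCl2 (2 mol%), DMF, rt
Reagents that add atoms: none
Why: Nozaki–Hiyama–Kishi coupling: zerovalent nickel inserts into the C–I bond, the alkenyl group passes to trivalent chromium and adds chemoselectively to the hindered aldehyde, and the chromium alkoxide is too weakly nucleophilic to take the neighbouring aryl silyl group; the new carbinol forms as both epimers, which is immaterial because C1 becomes a carbonyl in step 13.

Step 11
Reactants: 18 (3S)-3-(tert-butyldimethylsilyloxy)-1-{3-methoxy-2-[1-(triethylsilyloxy)prop-2-en-1-yl]-6-(triisopropylsilyloxy)phenyl}-6-methyl-2-methylidenehept-5-en-1-ol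
Product: 19 (3S)-3-(tert-butyldimethylsilyloxy)-1-[2-(1-hydroxyprop-2-en-1-yl)-3-methoxy-6-(triisopropylsilyloxy)phenyl]-6-methyl-2-methylidenehept-5-en-1-ol (mixture of carbinol epimers)
Conditions: HF·pyridine, pyridine, THF, 0 °C
Reagents that add atoms: none
Why: Acidic fluoride cleaves the secondary alkyl triethylsilyl ether far faster than the alkyl tert-butyldimethylsilyl ether and the aryl triisopropylsilyl ether, and the pyridine buffer keeps the doubly activated carbinols from ionising.

Step 12
Reactants: 19 (3S)-3-(tert-butyldimethylsilyloxy)-1-[2-(1-hydroxyprop-2-en-1-yl)-3-methoxy-6-(triisopropylsilyloxy)phenyl]-6-methyl-2-methylidenehept-5-en-1-ol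
Product: 20 2-[(1S)-1-(tert-butyldimethylsilyloxy)-4-methylpent-3-en-1-yl]-5-methoxy-8-(triisopropylsilyloxy)-1,4-dihydronaphthalene-1,4-diol (mixture of carbinol epimers)
Conditions: second-generation Grubbs catalyst RuCl2(H2IMes)(PCy3)(=CHPh) (5 mol%), 1,4-benzoquinone (10 mol%), CH2Cl2 (5 mM), 40 °C
Reagents that add atoms: none
Why: The benzylidene catalyst exchanges with the monosubstituted vinyl group of the 1-hydroxyallyl arm, whose free allylic hydroxyl speeds loading, to give a ruthenium alkylidene at the future C3. This alkylidene adds [2+2] to the 1,1-disubstituted alkene of the other arm and the metallacyclobutane cycloreverts, forming C2=C3 and releasing ethene. The closest known reaction type is ring-closing metathesis of benzenes bearing two ortho allylic carbinol arms to 1,4-dihydronaphthalenes. Ring B closes as a six-membered carbocycle by alkene–alkene metathesis between the ends of two arms on adjacent ring A carbons. No stereocentre is formed; C1′ is a spectator and the two carbinol centres are carried as mixtures. The step needs chemoselectivity among three alkenes, and the substrate secures it: only the vinyl/1,1-disubstituted pair can give a six-membered ring, the trisubstituted C3′=C4′ alkene could close only a nine-membered ring or a cyclobutene, and high dilution disfavours cross-metathesis. Benzoquinone intercepts ruthenium hydrides that would isomerise the allylic carbinols to ketones, and the neutral medium avoids loss of water from the product to a naphthol.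

Step 13
Reactants: 20 2-[(1S)-1-(tert-butyldimethylsilyloxy)-4-methylpent-3-en-1-yl]-5-methoxy-8-(triisopropylsilyloxy)-1,4-dihydronaphthalene-1,4-diol
Product: 21 2-[(1S)-1-(tert-butyldimethylsilyloxy)-4-methylpent-3-en-1-yl]-5-methoxy-8-(triisopropylsilyloxy)naphthalene-1,4-dione
Conditions: Dess–Martin periodinane (3 equiv), pyridine, CH2Cl2, 0 °C → rt
Reagents that add atoms: none
Why: Dess–Martin oxidation of the two benzylic, allylic carbinols gives the ene-dione, that is the quinone, directly; should the mono-oxidised intermediate tautomerise to the naphthalenediol, the same reagent oxidises it to the same quinone, and pyridine buffers the acetic acid released.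

Step 14
Reactants: 21 2-[(1S)-1-(tert-butyldimethylsilyloxy)-4-methylpent-3-en-1-yl]-5-methoxy-8-(triisopropylsilyloxy)naphthalene-1,4-dione
Product: 22 8-hydroxy-2-[(1S)-1-hydroxy-4-methylpent-3-en-1-yl]-5-methoxynaphthalene-1,4-dione
Conditions: Bu4NF, AcOH (1:1), THF, 0 °C → rt
Reagents that add atoms: none
Why: Fluoride desilylation: the aryl silyl ether peri to C1=O is cleaved at once and the secondary alkyl silyl ether more slowly, while acetic acid keeps the medium from becoming basic enough to damage the quinone.

Step 15
Reactants: 22 8-hydroxy-2-[(1S)-1-hydroxy-4-methylpent-3-en-1-yl]-5-methoxynaphthalene-1,4-dione; 23 3-methylbut-2-enoic acid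
Product: 24 (1S)-1-(8-hydroxy-5-methoxy-1,4-dioxo-1,4-dihydronaphthalen-2-yl)-4-methylpent-3-en-1-yl 3-methylbut-2-enoate
Conditions: DCC, DMAP (cat.), CH2Cl2, 0 °C → rt
Reagents that add atoms: none
Why: Steglich esterification: the carbodiimide-activated acid acylates the aliphatic C1′ hydroxyl, while the C8 phenol, held in a hydrogen bond to C1=O, is not acylated under these conditions; no bond to C1′ is broken, so the configuration is retained.

## Compound list

1 | 4-methylpent-3-enoic acid | CC(C)=CCC(=O)O | starting material
2 | 1-(4-methylpent-3-enoyl)imidazole | CC(C)=CCC(=O)n1ccnc1 | intermediate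
3 | N-methoxy-N,4-dimethylpent-3-enamide | CC(C)=CCC(=O)N(C)OC | intermediate
4 | 6-methyl-1-(trimethylsilyl)hept-5-en-1-yn-3-one | CC(C)=CCC(=O)C#C[Si](C)(C)C | intermediate
5 | (S)-6-methyl-1-(trimethylsilyl)hept-5-en-1-yn-3-ol | C[Si](C)(C)C#C[C@H](CC=C(C)C)O | intermediate
6 | (S)-6-methylhept-5-en-1-yn-3-ol | C#C[C@H](CC=C(C)C)O | intermediate
7 | (S)-tert-butyldimethyl[(6-methylhept-5-en-1-yn-3-yl)oxy]silane | C#C[C@H](CC=C(C)C)O[Si](C)(C)C(C)(C)C | intermediate
8 | (S)-tert-butyldimethyl{[6-methyl-2-(tributylstannyl)hepta-1,5-dien-3-yl]oxy}silane | C=C([Sn](CCCC)(CCCC)CCCC)[C@H](CC=C(C)C)O[Si](C)(C)C(C)(C)C | intermediate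
9 | (S)-tert-butyl[(2-iodo-6-methylhepta-1,5-dien-3-yl)oxy]dimethylsilane | C=C(I)[C@H](CC=C(C)C)O[Si](C)(C)C(C)(C)C | intermediate
10 | 2-bromo-4-methoxyphenol | COc1ccc(O)c(Br)c1 | starting material
11 | (2-bromo-4-methoxyphenoxy)triisopropylsilane | COc1ccc(O[Si](C(C)C)(C(C)C)C(C)C)c(Br)c1 | intermediate
12 | acrolein (prop-2-enal) | C=CC=O | starting material
13 | [2-bromo-6-methoxy-3-(triisopropylsilyloxy)phenyl]lithium | COc1ccc(O[Si](C(C)C)(C(C)C)C(C)C)c(Br)c1[Li] | intermediate
14 | lithium 1-[2-bromo-6-methoxy-3-(triisopropylsilyloxy)phenyl]prop-2-en-1-olate (racemic) | C=CC(O[Li])c1c(OC)ccc(O[Si](C(C)C)(C(C)C)C(C)C)c1Br | intermediate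
15 | {2-bromo-4-methoxy-3-[1-(triethylsilyloxy)prop-2-en-1-yl]phenoxy}triisopropylsilane (racemic) | C=CC(O[Si](CC)(CC)CC)c1c(OC)ccc(O[Si](C(C)C)(C(C)C)C(C)C)c1Br | intermediate
16 | {3-methoxy-2-[1-(triethylsilyloxy)prop-2-en-1-yl]-6-(triisopropylsilyloxy)phenyl}lithium (racemic) | C=CC(O[Si](CC)(CC)CC)c1c(OC)ccc(O[Si](C(C)C)(C(C)C)C(C)C)c1[Li] | intermediate
17 | 3-methoxy-2-[1-(triethylsilyloxy)prop-2-en-1-yl]-6-(triisopropylsilyloxy)benzaldehyde (racemic) | C=CC(O[Si](CC)(CC)CC)c1c(OC)ccc(O[Si](C(C)C)(C(C)C)C(C)C)c1C=O | intermediate
18 | (3S)-3-(tert-butyldimethylsilyloxy)-1-{3-methoxy-2-[1-(triethylsilyloxy)prop-2-en-1-yl]-6-(triisopropylsilyloxy)phenyl}-6-methyl-2-methylidenehept-5-en-1-ol (mixture of carbinol epimers) | C=CC(O[Si](CC)(CC)CC)c1c(OC)ccc(O[Si](C(C)C)(C(C)C)C(C)C)c1C(O)C(=C)[C@H](CC=C(C)C)O[Si](C)(C)C(C)(C)C | intermediate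
19 | (3S)-3-(tert-butyldimethylsilyloxy)-1-[2-(1-hydroxyprop-2-en-1-yl)-3-methoxy-6-(triisopropylsilyloxy)phenyl]-6-methyl-2-methylidenehept-5-en-1-ol (mixture of carbinol epimers) | C=CC(O)c1c(OC)ccc(O[Si](C(C)C)(C(C)C)C(C)C)c1C(O)C(=C)[C@H](CC=C(C)C)O[Si](C)(C)C(C)(C)C | intermediate
20 | 2-[(1S)-1-(tert-butyldimethylsilyloxy)-4-methylpent-3-en-1-yl]-5-methoxy-8-(triisopropylsilyloxy)-1,4-dihydronaphthalene-1,4-diol (mixture of carbinol epimers) | OC1C=C([C@H](CC=C(C)C)O[Si](C)(C)C(C)(C)C)C(O)c2c(O[Si](C(C)C)(C(C)C)C(C)C)ccc(OC)c12 | intermediate
21 | 2-[(1S)-1-(tert-butyldimethylsilyloxy)-4-methylpent-3-en-1-yl]-5-methoxy-8-(triisopropylsilyloxy)naphthalene-1,4-dione | COc1ccc(O[Si](C(C)C)(C(C)C)C(C)C)c2c1C(=O)C=C([C@H](CC=C(C)C)O[Si](C)(C)C(C)(C)C)C2=O | intermediate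
22 | 8-hydroxy-2-[(1S)-1-hydroxy-4-methylpent-3-en-1-yl]-5-methoxynaphthalene-1,4-dione | COc1ccc(O)c2c1C(=O)C=C([C@H](CC=C(C)C)O)C2=O | intermediate
23 | 3-methylbut-2-enoic acid | CC(C)=CC(=O)O | starting material
24 | (1S)-1-(8-hydroxy-5-methoxy-1,4-dioxo-1,4-dihydronaphthalen-2-yl)-4-methylpent-3-en-1-yl 3-methylbut-2-enoate (CNP0299347.1) | COc1ccc(O)c2c1C(=O)C=C([C@H](CC=C(C)C)OC(=O)C=C(C)C)C2=O | target

## Step count and least certain steps

Total step count: 15. Longest linear sequence: 12 steps (steps 1–6, then 10–15, counted from 1). The arene branch (steps 7–9) joins at step 10.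

Step 12 (key step). Most likely to go wrong: ruthenium hydrides formed as the catalyst ages isomerise the free allylic carbinols to ketones. Closure onto the crowded 1,1-disubstituted alkene may also be slow enough for dimerisation to compete, and the product loses water to a naphthol on any trace of acid. The fallback sets out from 18. The remaining carbinol is silylated (Et3SiOTf, 2,6-lutidine) to give tert-butyl{[(3S)-1-{3-methoxy-2-[1-(triethylsilyloxy)prop-2-en-1-yl]-6-(triisopropylsilyloxy)phenyl}-6-methyl-2-methylidene-1-(triethylsilyloxy)hept-5-en-3-yl]oxy}dimethylsilane F1, in which neither carbinol can isomerise or ionise. Ring B is closed on this substrate with the same catalyst in hot toluene to give 2-[(1S)-1-(tert-butyldimethylsilyloxy)-4-methylpent-3-en-1-yl]-5-methoxy-1,4-bis(triethylsilyloxy)-8-(triisopropylsilyloxy)-1,4-dihydronaphthalene F2. Both triethylsilyl groups are then removed with pyridine-buffered HF·pyridine, and the route is rejoined at 20.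

Step 10. Most likely to go wrong: slow addition of the alkenylchromium to the doubly ortho-substituted aldehyde, which leaves time for protonation of the organometallic and for reductive dimerisation of the aldehyde by divalent chromium. The fallback sets out from 9 and replaces the chromium chemistry by iodine–lithium exchange (t-BuLi, Et2O, −78 °C) and addition of the alkenyllithium to 17 at −78 °C. It comes back at 18 and makes no new compound (F0).

Step 9. Most likely to go wrong: migration of the triethylsilyl group from oxygen to the lithiated ring carbon, or protonation of the crowded aryllithium before it meets the formamide. The fallback sets out from 11 and installs the formyl carbon first, on an unhindered aryllithium that carries no alkyl silyl ether. Bromine–lithium exchange and formylation (n-BuLi, THF, −78 °C; DMF) give 5-methoxy-2-(triisopropylsilyloxy)benzaldehyde F3. Acetalisation (HC(OMe)3, pyridinium tosylate, MeOH) gives [2-(dimethoxymethyl)-4-methoxyphenoxy]triisopropylsilane F4. Lithiation between the acetal and the methoxy group (n-BuLi, Et2O, 0 °C), addition to 12 and silylation in the flask give {2-(dimethoxymethyl)-4-methoxy-3-[1-(triethylsilyloxy)prop-2-en-1-yl]phenoxy}triisopropylsilane F5. Mild hydrolysis of the acetal (oxalic acid on wet silica gel, CH2Cl2) rejoins the route at 17.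

Step 6. Most likely to go wrong: delivery of tin to the terminal carbon, which after iodination would give a 1-iodoalkene that cannot furnish a 1,1-disubstituted alkene. The fallback sets out from 7 and uses no hydrometalation. Syn-iodoboration with B-iodo-9-borabicyclo[3.3.1]nonane (pentane, −20 °C) places iodine on the internal carbon by the polarity of the B–I addition, giving 9-[(1Z,3S)-3-(tert-butyldimethylsilyloxy)-2-iodo-6-methylhepta-1,5-dien-1-yl]-9-borabicyclo[3.3.1]nonane F6. Protodeboronation with acetic acid comes back at 9.

Step 14. Most likely to go wrong: decomposition of the quinone by the basic fluoride medium during the slow cleavage of the secondary alkyl silyl ether. The fallback sets out from 21 and changes the order of events. HF·pyridine in THF removes only the alkyl silyl group, giving 2-[(1S)-1-hydroxy-4-methylpent-3-en-1-yl]-5-methoxy-8-(triisopropylsilyloxy)naphthalene-1,4-dione F7. Esterification with 23 (DCC, DMAP) gives (1S)-1-[5-methoxy-1,4-dioxo-8-(triisopropylsilyloxy)-1,4-dihydronaphthalen-2-yl]-4-methylpent-3-en-1-yl 3-methylbut-2-enoate F8. A brief treatment with Bu4NF/AcOH at 0 °C then cleaves the labile aryl silyl ether and comes back at 24.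

## Further compounds

F1 | step 12 | tert-butyl{[(3S)-1-{3-methoxy-2-[1-(triethylsilyloxy)prop-2-en-1-yl]-6-(triisopropylsilyloxy)phenyl}-6-methyl-2-methylidene-1-(triethylsilyloxy)hept-5-en-3-yl]oxy}dimethylsilane | C=CC(O[Si](CC)(CC)CC)c1c(OC)ccc(O[Si](C(C)C)(C(C)C)C(C)C)c1C(O[Si](CC)(CC)CC)C(=C)[C@H](CC=C(C)C)O[Si](C)(C)C(C)(C)C
F2 | step 12 | 2-[(1S)-1-(tert-butyldimethylsilyloxy)-4-methylpent-3-en-1-yl]-5-methoxy-1,4-bis(triethylsilyloxy)-8-(triisopropylsilyloxy)-1,4-dihydronaphthalene | CC[Si](CC)(CC)OC1C=C([C@H](CC=C(C)C)O[Si](C)(C)C(C)(C)C)C(O[Si](CC)(CC)CC)c2c(O[Si](C(C)C)(C(C)C)C(C)C)ccc(OC)c12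
F0 | step 10 | none | none
F3 | step 9 | 5-methoxy-2-(triisopropylsilyloxy)benzaldehyde | COc1ccc(O[Si](C(C)C)(C(C)C)C(C)C)c(C=O)c1
F4 | step 9 | [2-(dimethoxymethyl)-4-methoxyphenoxy]triisopropylsilane | COc1ccc(O[Si](C(C)C)(C(C)C)C(C)C)c(C(OC)OC)c1
F5 | step 9 | {2-(dimethoxymethyl)-4-methoxy-3-[1-(triethylsilyloxy)prop-2-en-1-yl]phenoxy}triisopropylsilane | C=CC(O[Si](CC)(CC)CC)c1c(OC)ccc(O[Si](C(C)C)(C(C)C)C(C)C)c1C(OC)OC
F6 | step 6 | 9-[(1Z,3S)-3-(tert-butyldimethylsilyloxy)-2-iodo-6-methylhepta-1,5-dien-1-yl]-9-borabicyclo[3.3.1]nonane | I/C(=C\B1C2CCCC1CCC2)[C@H](CC=C(C)C)O[Si](C)(C)C(C)(C)C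
F7 | step 14 | 2-[(1S)-1-hydroxy-4-methylpent-3-en-1-yl]-5-methoxy-8-(triisopropylsilyloxy)naphthalene-1,4-dione | COc1ccc(O[Si](C(C)C)(C(C)C)C(C)C)c2c1C(=O)C=C([C@H](CC=C(C)C)O)C2=O
F8 | step 14 | (1S)-1-[5-methoxy-1,4-dioxo-8-(triisopropylsilyloxy)-1,4-dihydronaphthalen-2-yl]-4-methylpent-3-en-1-yl 3-methylbut-2-enoate | COc1ccc(O[Si](C(C)C)(C(C)C)C(C)C)c2c1C(=O)C=C([C@H](CC=C(C)C)OC(=O)C=C(C)C)C2=O
A1 | alternative 1 | (S)-2-{1-[1-(methoxymethoxy)-5-methoxy-8-(triisopropylsilyloxy)naphthalen-2-yl]-4-methylpent-3-enyl}-4,4,5,5-tetramethyl-1,3,2-dioxaborolane | COCOc1c([C@H](CC=C(C)C)B2OC(C)(C)C(C)(C)O2)ccc2c(OC)ccc(O[Si](C(C)C)(C(C)C)C(C)C)c12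
A2 | alternative 1 | 2-[1-(methoxymethoxy)-5-methoxy-8-(triisopropylsilyloxy)naphthalen-2-yl]-4,4,5,5-tetramethyl-1,3,2-dioxaborolane | COCOc1c(B2OC(C)(C)C(C)(C)O2)ccc2c(OC)ccc(O[Si](C(C)C)(C(C)C)C(C)C)c12
A3 | alternative 1 | vinyllithium | [Li]C=C
A4 | alternative 1 | 2-methylprop-1-en-1-yl trifluoromethanesulfonate | CC(C)=COS(=O)(=O)C(F)(F)F
A5 | alternative 2 | (S)-7-[1-(tert-butyldimethylsilyloxy)-4-methylpent-3-enyl]-4,5,8-trimethoxy-2-(trimethylsilyl)naphthalen-1-ol | COc1cc([C@H](CC=C(C)C)O[Si](C)(C)C(C)(C)C)c(OC)c2c(O)c([Si](C)(C)C)cc(OC)c12
A6 | alternative 2 | pentacarbonyl{[4-((S)-1-(tert-butyldimethylsilyloxy)-4-methylpent-3-enyl)-2,5-dimethoxyphenyl](methoxy)methylidene}chromium | COC(=[Cr])c1cc(OC)c([C@H](CC=C(C)C)O[Si](C)(C)C(C)(C)C)cc1OC.[C-]#[O+].[C-]#[O+].[C-]#[O+].[C-]#[O+].[C-]#[O+]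
A7 | alternative 2 | ethynyltrimethylsilane | C#C[Si](C)(C)C
A8 | alternative 3 | (S)-1-[8-hydroxy-5-methoxy-4-(methoxymethoxy)naphthalen-2-yl]-4-methylpent-3-enyl 3-methylbut-2-enoate | COCOc1cc([C@H](CC=C(C)C)OC(=O)C=C(C)C)cc2c(O)ccc(OC)c12
A9 | alternative 3 | (S)-1-[3-(methoxymethoxy)-5-(trifluoromethylsulfonyloxy)-4-(trimethylsilyl)phenyl]-4-methylpent-3-enyl 3-methylbut-2-enoate | COCOc1cc([C@H](CC=C(C)C)OC(=O)C=C(C)C)cc(OS(=O)(=O)C(F)(F)F)c1[Si](C)(C)C
A10 | alternative 3 | 2-methoxyfuran | COc1ccco1
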